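**Assumption:** CIP analysis of the given SMILES gives (2R, 9'R, 3'E, 7'E), and the route is planned for that isomer. Preparation of catalysts and ligands is not counted as steps.

## Retrosynthetic overview
1. The last C–C bond is C2'–C3' (sp3–sp2), made by B-alkyl Suzuki coupling of a 2-vinylchroman (carries C2) with an (E)-alkenyl iodide (carries C3'–C13' and C9'). Global desilylation follows.
2. Only one ring is built, the dihydropyran of the chroman, on a purchased arene. It comes from a new catalytic asymmetric [4+2] of an unsubstituted o-quinone methide with isoprene, which forms C3–C4 and O1–C2 and sets C2.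
3. The o-quinone methide precursor (a salicyl alcohol) comes from 2-methylhydroquinone by mono-silylation, ortho-formylation and reduction.
4. The side chain starts from pent-4-yn-1-ol. Carboalumination/iodination gives E-C3'=C4', and oxidation followed by a stabilised Wittig gives E-C7'=C8'. Brown allylation sets C9' (R), and cross-metathesis then converts allyl to prenyl.

## Route

**Step 1**
Reactants: 1, 2-methylhydroquinone
Product: 2, 2-methyl-4-(triisopropylsilyloxy)phenol
Conditions: TIPSCl (1.0 equiv), imidazole, DMF, 0 °C → rt
Reagents that add atoms: TIPSCl, CC(C)[Si](Cl)(C(C)C)C(C)C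
Why: This is a sterically controlled mono-silylation in which the bulky silyl chloride reacts at the OH that has no ortho-methyl group, leaving free the hindered OH that becomes O1.

**Step 2**
Reactants: 2
Product: 3, 2-hydroxy-3-methyl-5-(triisopropylsilyloxy)benzaldehyde
Conditions: MgCl2, Et3N, (CH2O)n, MeCN, reflux
Reagents that add atoms: paraformaldehyde (as formaldehyde), C=O
Why: In this Casnati–Skattebøl ortho-formylation the magnesium phenoxide directs formaldehyde to the only free ortho position, and the aryl TIPS ether survives.

**Step 3**
Reactants: 3
Product: 4, 2-(hydroxymethyl)-6-methyl-4-(triisopropylsilyloxy)phenol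
Conditions: NaBH4, THF/MeOH, 0 °C
Reagents that add atoms: none
Why: Simple borohydride reduction of the aldehyde gives the salicyl alcohol, which is kept cold and free of acid.

**Step 4 (new key step)**
Reactants: 4; 5, isoprene (10 equiv)
Product: 6, (2S)-2-ethenyl-2,8-dimethyl-6-(triisopropylsilyloxy)chroman. The descriptor is S only because vinyl outranks C3; the spatial arrangement is that of 2R in the target.
Conditions: confined BINOL-derived N-triflyl imidodiphosphorimidate (IDPi, 3,3'-aryl = 3,5-(CF3)2C6H3 as the first choice, 5 mol %), 5 Å MS, cyclohexane/CHCl3, −10 °C, 4 added by syringe pump over 12 h, then Et3N quench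
Reagents that add atoms: isoprene (5), C=CC(C)=C
Why: Proposed new method: this is a catalytic enantioselective inverse-electron-demand oxa-[4+2] of a non-stabilised (CH2-terminated) o-quinone methide with an unactivated feedstock diene, in which the strong confined acid ionises the benzylic C–OH of 4 (water is taken up by the sieves) to an O-protonated o-quinone methide that stays hydrogen-bonded to the chiral anion, isoprene attacks the exocyclic CH2 through its most nucleophilic terminus C1 (tertiary-allylic cation character develops at C2, so only the 2-methyl-2-vinyl regioisomer can close a six-membered ring), and the phenolic O collapses on C2 in a concerted-asynchronous step next to the anion, so the methyl and vinyl faces are told apart inside the pocket and the quaternary C2 centre is set; the sense of induction cannot be predicted, so the catalyst antipode giving (S)-6 is chosen after a first run (both BINOL antipodes are available) and checked against AAA-derived material; rearomatisation drives the reaction, and slow addition with excess diene suppresses o-quinone methide oligomerisation; the closest known reaction types are the racemic thermal or acid-promoted o-quinone methide/isoprene cycloaddition, chiral phosphoric acid [4+2] reactions of aryl-stabilised o-quinone methides with styrenes, enol ethers and enamides, and IDPi-catalysed hetero-Diels–Alder and hydroalkoxylation reactions of simple dienes and olefins.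

**Step 5**
Reactants: 7, pent-4-yn-1-ol
Product: 8, (E)-5-iodo-4-methylpent-4-en-1-ol
Conditions: AlMe3 (3 equiv), Cp2ZrCl2 (0.25 equiv), CH2Cl2, 0 °C → rt; then I2, THF, −30 °C
Reagents that add atoms: trimethylaluminium, C[Al](C)C; iodine, II
Why: Negishi Zr-catalysed syn-carboalumination followed by iodinolysis with retention gives the (E)-trisubstituted alkenyl iodide, which fixes the C3'=C4' geometry.

**Step 6**
Reactants: 8
Product: 9, (E)-5-iodo-4-methylpent-4-enal
Conditions: Dess–Martin periodinane, NaHCO3, CH2Cl2, 0 °C → rt
Reagents that add atoms: none
Why: This mild, buffered alcohol oxidation leaves the alkenyl iodide untouched.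

**Step 7**
Reactants: 9
Product: 10, (2E,6E)-7-iodo-2,6-dimethylhepta-2,6-dienal
Conditions: Ph3P=C(CH3)CHO (1.2 equiv), toluene, 90 °C
Reagents that add atoms: 2-(triphenylphosphoranylidene)propanal, CC(C=O)=P(c1ccccc1)(c1ccccc1)c1ccccc1
Why: The Wittig olefination with a stabilised ylide gives the (E)-2-methyl enal with high selectivity and so fixes the C7'=C8' geometry.

**Step 8**
Reactants: 10
Product: 11, (4R,5E,9E)-10-iodo-5,9-dimethyldeca-1,5,9-trien-4-ol
Conditions: Ipc2B(allyl) [from Ipc2BOMe and allylMgBr] of the handedness that delivers (R)-11, Et2O, −100 → −78 °C; then NaOH, H2O2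
Reagents that add atoms: B-allyldiisopinocampheylborane, C=CCB(C1CC2CC(C1C)C2(C)C)C1CC2CC(C1C)C2(C)C
Why: Brown asymmetric allylboration proceeds through a closed chair transition state, the reagent enantiomer is chosen to attack the Re face of the α-methyl enal, and the product is the R carbinol, which sets C9'.

**Step 9**
Reactants: 11
Product: 12, TBS ether of 11, (4R,5E,9E)-4-(tert-butyldimethylsilyloxy)-10-iodo-5,9-dimethyldeca-1,5,9-triene
Conditions: TBSCl, imidazole, DMAP (cat.), DMF, rt
Reagents that add atoms: TBSCl, CC(C)(C)[Si](C)(C)Cl
Why: Standard silylation does not touch the stereocentre and prevents Ru–H isomerisation of the allylic alcohol in the next step.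

**Step 10**
Reactants: 12
Product: 13, (5R,6E,10E)-5-(tert-butyldimethylsilyloxy)-11-iodo-2,6,10-trimethylundeca-2,6,10-triene
Conditions: Grubbs II (3 mol %), 2-methyl-2-butene/CH2Cl2 (1:1), 40 °C, sealed tube
Reagents that add atoms: 2-methyl-2-butene, CC=C(C)C
Why: In this olefin cross-metathesis only the terminal alkene engages, exchanging =CH2 for =C(CH3)2 to give the linear prenyl terminus, while the trisubstituted alkene and the trisubstituted alkenyl iodide are inert.

**Step 11**
Reactants: 6; 13
Product: 14, (2R)-2-[(3E,7E,9R)-9-(tert-butyldimethylsilyloxy)-4,8,12-trimethyltrideca-3,7,11-trienyl]-2,8-dimethyl-6-(triisopropylsilyloxy)chroman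
Conditions: 6, 9-BBN, THF, 0 °C → rt; then aq K3PO4, 13, PdCl2(dppf) (5 mol %), AsPh3, DMF, rt
Reagents that add atoms: none (9-BBN contributes only H)
Why: Anti-Markovnikov hydroboration of the only alkene in 6 is followed by B-alkyl Suzuki–Miyaura coupling with retention of the (E)-iodide geometry, no stereocentre is touched, and any loss of the aryl TIPS group does not matter because it is removed in the next step.

**Step 12**
Reactants: 14
Product: 15, sargachromanol C
Conditions: TBAF (AcOH-buffered), degassed THF, 0 °C → rt
Reagents that add atoms: none
Why: Fluoride cleaves both silyl ethers under conditions that neither ionise the allylic alcohol nor affect C2 or C9', and air is excluded to protect the chromanol.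

## Compound list
1 | 2-methylhydroquinone | Cc1cc(O)ccc1O | starting material
2 | 2-methyl-4-(triisopropylsilyloxy)phenol | Cc1cc(O[Si](C(C)C)(C(C)C)C(C)C)ccc1O | intermediate
3 | 2-hydroxy-3-methyl-5-(triisopropylsilyloxy)benzaldehyde | Cc1cc(O[Si](C(C)C)(C(C)C)C(C)C)cc(C=O)c1O | intermediate
4 | 2-(hydroxymethyl)-6-methyl-4-(triisopropylsilyloxy)phenol | Cc1cc(O[Si](C(C)C)(C(C)C)C(C)C)cc(CO)c1O | intermediate
5 | isoprene | C=CC(C)=C | starting material
6 | (2S)-2-ethenyl-2,8-dimethyl-6-(triisopropylsilyloxy)chroman | C=C[C@]1(C)CCc2cc(O[Si](C(C)C)(C(C)C)C(C)C)cc(C)c2O1 | intermediate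
7 | pent-4-yn-1-ol | C#CCCCO | starting material
8 | (E)-5-iodo-4-methylpent-4-en-1-ol | OCCC/C(C)=C/I | intermediate
9 | (E)-5-iodo-4-methylpent-4-enal | O=CCC/C(C)=C/I | intermediate
10 | (2E,6E)-7-iodo-2,6-dimethylhepta-2,6-dienal | O=C/C(C)=C/CC/C(C)=C/I | intermediate
11 | (4R,5E,9E)-10-iodo-5,9-dimethyldeca-1,5,9-trien-4-ol | C=CC[C@@H](O)/C(C)=C/CC/C(C)=C/I | intermediate
12 | (4R,5E,9E)-4-(TBSO)-10-iodo-5,9-dimethyldeca-1,5,9-triene | C=CC[C@@H](O[Si](C)(C)C(C)(C)C)/C(C)=C/CC/C(C)=C/I | intermediate
13 | (5R,6E,10E)-5-(TBSO)-11-iodo-2,6,10-trimethylundeca-2,6,10-triene | CC(C)=CC[C@@H](O[Si](C)(C)C(C)(C)C)/C(C)=C/CC/C(C)=C/I | intermediate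
14 | bis-silyl sargachromanol C (2R,9'R) | CC(C)=CC[C@@H](O[Si](C)(C)C(C)(C)C)/C(C)=C/CC/C(C)=C/CC[C@]1(C)CCc2cc(O[Si](C(C)C)(C(C)C)C(C)C)cc(C)c2O1 | intermediate
15 | sargachromanol C, (2R)-2-[(3E,7E,9R)-9-hydroxy-4,8,12-trimethyltrideca-3,7,11-trienyl]-2,8-dimethylchroman-6-ol | CC(C)=CC[C@@H](O)/C(C)=C/CC/C(C)=C/CC[C@]1(C)CCc2cc(O)cc(C)c2O1 | target

## Summary
**Total steps:** 12.
**Longest linear sequence:** 8 (7 → 8 → 9 → 10 → 11 → 12 → 13 → 14 → 15). The chroman branch takes 4 steps to reach 6.

**Three steps most likely to fail**
1. **Step 4 (the new asymmetric o-quinone methide/isoprene [4+2]).**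
   - Risks: sluggish ionisation of the primary benzylic alcohol, oligomerisation of the o-quinone methide or of isoprene, modest ee, and acid-induced racemisation of the tertiary allylic aryl ether.
   - Fallback (known chemistry): Pd-catalysed intramolecular asymmetric allylic alkylation. Aldehyde 3 is taken through Wittig methylenation, 9-BBN/Suzuki coupling with (Z)-3-iodobut-2-en-1-ol and methyl carbonate formation. Cyclisation with Pd2(dba)3, the DACH-phenyl Trost ligand and AcOH then gives 6, with the ligand antipode chosen for (S)-6.
2. **Step 11 (B-alkyl Suzuki fragment union).**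
   - Risks: protodeboronation, β-hydride elimination and slow coupling.
   - Fallback: disconnect at C1'–C2' instead. Ozonolysis/NaBH4 of 6 gives the chroman-2-ylmethanol, which is converted to its triflate. The triflate is alkylated with the lithiated (E,E)-allylic phenyl sulfone of the C2'–C13' chain. That sulfone is made from geranyl acetate by SeO2 oxidation, allylation with Ipc2B(allyl) as in Step 8 and cross-metathesis as in Step 10. Reductive desulfonylation with Pd/LiEt3BH completes the chain.
3. **Step 10 (allyl to prenyl cross-metathesis).**
   - Risks: incomplete exchange leaving a crotyl by-product, and alkene isomerisation.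
   - Fallback: install the prenyl group directly and set C9' by reduction. An α-selective prenylbarium addition to enal 10 gives the racemic carbinol, which is oxidised to the dienone. (S)-Me-CBS/catecholborane reduction then gives the (R)-alcohol, which is protected as its TBS ether to give 13.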